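Locants C1–C11, O4 and O6 used in the discussion are those of the target, 8,10-dibromo-7,11,11-trimethyl-3-(prop-1-en-2-yl)-4,6-dioxatricyclo[5.4.0.0(1,5)]undec-9-ene (compound 26).

## Analysis of the target

- Compound 26 is a C15 dibromide in which a cyclohexene (ring A: C1, C7, C8, C9, C10, C11), an oxetane (ring B: C1, C5, O6, C7) and an oxolane (ring C: C1, C2, C3, O4, C5) all share C1; C5 is an acetal carbon common to rings B and C.
- It has five stereocentres (1S,3R,5S,7S,8S). O6 on C7 and C5 on C1 are necessarily cis on ring A, with the C7 methyl and the C2 methylene on the other face. The C8 bromine is trans to O6. The isopropenyl group at C3 lies on the face of ring C turned toward C11 and away from C7. C5 is fixed by the ring fusion.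
- C11 (CMe2), C1 and C7 are three fully substituted carbons in a row; this is the steric problem of any synthesis.
- Sensitive functions are the strained oxetane acetal (acid), the secondary allylic bromide at C8 beside it (ionisation), the vinylic bromide at C10, and the isopropenyl group. The last excludes ozone, osmium and strong electrophiles and makes the C3–O4 bond allylic.
- The plan rests on one feature of ring A: C11 is bonded to the bromine-bearing vinylic carbon C10, and C10 is β to C8 through C9. If C8 is a ketone and C9–C10 a bromoalkyne, a tertiary radical at C11 can close ring A on C10 with the halogen already in place.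
- The radical can come from a carboxyl group on C11, so the problem reduces to an α,α-dimethyl carboxylic acid tethered to a bromoalkynyl ketone.

## Retrosynthetic reasoning

**26 ⇒ 25 (C8–Br).** A secondary allylic bromide next to an acetal would not survive hydride, fluoride or base, so it is made last from the C8-epimeric alcohol 25 by a substitution that inverts. The forward step must displace at a carbon next to the fully substituted C7 without ionising the allyl system or the acetal.

**25 ⇒ 24 ⇒ 23 (O6–C5).** The oxetane is cut at the acetal carbon, not at C7–O6, because C7 is tertiary and cannot be a displacement site. This leads through silyl ether 24 to hydroxy lactol 23, in which the tertiary hydroxyl on C7 is already cis to C5. The strained ring is thus made late and under non-acidic conditions. The C8 oxygen must be masked, since a free hydroxyl there would close a five-membered acetal instead.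

**23 ⇒ 22 ⇒ 21 ⇒ 20 ⇒ 19 (functional group changes).** The lactol comes from lactone 22, the tertiary hydroxyl from its triethylsilyl ether 21, the C8 silyl ether from alcohol 20, and 20 from enone 19 by hydride delivery anti to the C7 silyloxy group. This returns C8 to the ketone and C5 to the lactone level, the two oxidation states the key disconnection needs.

**19 ⇒ 18 (C10–C11, key disconnection).** C11 carries no functional group, so the bond to C10 is cut homolytically: C11 becomes the site of a carboxyl group and C9–C10 a bromoalkyne conjugated to the C8 ketone. The gain is ring A with the C10 bromine and the C8 oxygen both delivered by the acceptor. The three contiguous quaternary carbons already exist in acid 18 and are not formed in the ring closure. The forward step must generate the tertiary radical by decarboxylation, add at the bromine-bearing carbon in the 6-endo mode, and keep the halogen.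

**18 ⇒ 16 ⇒ 15 ⇒ 13 + 14 (C8–C9).** The acid is unmasked last from tert-butyl ester 16, and the bromoalkyne comes from alkynylsilane 15. Ynone 15 is cut between C8 and C9 into Weinreb amide 13 and alkyne 14. The amide carbonyl becomes the ynone carbonyl with no redox step and no transition metal, which protects the allylic C3–O4 bond.

**13 ⇒ 12 ⇒ 11 (C7–CH3).** The methyl group on C7 is cut, not the C7–C8 or C1–C7 bond, because ketone 11 is flanked by the lactone carbonyl. A metal chelate fixes the conformation, and the two ketone faces are then distinguished by a ring CH2 against a tert-alkyl ester branch. The forward step must deliver methyl from the CH2 side.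

**11 ⇒ 9 + 10 (C1–C7).** The quaternary C1 is made by acylating the enolate of lactone 9 with oxamide 10, a small and strongly electrophilic sp2 partner. Its configuration follows from C3, because the electrophile enters anti to the isopropenyl group. The CMe2 branch is already on the enolate, since a tertiary carbon cannot be attached later by alkylation.

**9 ⇒ 7 + 3 (C1–C2 and lactone C–O).** The dianion of acid 7 opens epoxide 3 at its CH2 group and the hydroxy acid lactonises. The C3 stereocentre is brought in with 3.

**7 ⇒ 6 ⇒ 4 + 5; 3 ⇒ 2 ⇒ 1.** Acid 7 comes from diester 6 by hydrolysis of its unhindered ester, and 6 from ester 4 and bromide 5 by enolate alkylation, which creates the C11–C1 bond with the hindered carboxyl already protected. Epoxide 3 comes from racemic 2 by kinetic resolution, and 2 from aldehyde 1 by methylene transfer.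

## Alternatives that were turned down

**Alternative 1: Ireland–Claisen ring contraction (C1–C11).**
- Disconnection and key step: ring A is cut between C1 and C11. The δ-lactone A2, carrying a 1-bromo-2-methylprop-1-enyl group on its carbinol carbon, would be converted to its silyl ketene acetal (LiN(iPr)2, Me3SiCl) and rearranged on warming to the cyclohexene carboxylic acid A1.
- For: it is a pericyclic step of an established type. It transfers chirality from the lactone C–O centre to C1, and delivers the vinylic bromide and the C8 oxygen at the right oxidation level, so no ketone reduction is needed. On precedent and on C8 it is stronger than the chosen route.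
- Against: the C7 silyloxy group of A2 is β to the lactone carbonyl, so enolisation invites β-elimination. The rearrangement must join a fully substituted ketene acetal carbon to the CMe2 terminus of a tetrasubstituted bromoalkene in a constrained bicyclic transition state. A2 itself needs four stereocentres and a tetrasubstituted vinyl bromide. A1 still requires its two triethylsilyl ethers to be distinguished and the oxolane to be built.
- Comparison: the chosen strategy offers a precursor assembled from simple pieces around one purchased-level stereocentre, with the risk confined to one neutral, room-temperature step.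

**Alternative 2: copper hydride reductive aldol (C1–C7).**
- Disconnection and key step: ring A is cut between C1 and C7. [(Ph3P)CuH]6 would reduce butenolide A4 in conjugate fashion, and the copper enolate would add to the tethered methyl ketone to give hydroxy lactone A3.
- For: it makes the most congested bond intramolecularly and sets C1 and C7 together in a chelated cyclic transition state, with the C7 hydroxyl cis to the lactone carbonyl as the oxetane requires. On this bond it is stronger than steps 6 and 7 of the chosen route.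
- Against: A3 has a ketone at C10 and no vinylic bromide. Converting it requires enolisation toward C9 of a ketone whose β-carbon C8 carries a silyloxy group (elimination), followed by triflate-to-bromide exchange. A4 is a β-silyloxy 1,4-diketone with the same elimination problem.
- Comparison: the chosen strategy carries the C10 bromine through the ring closure and needs no later work on C10.

**Alternative 3: alkyne Prins bromocyclisation (C8–C9 and C10–Br).**
- Disconnection and key step: ring A is cut between C8 and C9. TiBr4 would activate the α-hydroxy aldehyde A6, the terminal alkyne carbon would attack it, and bromide would add to the internal alkyne carbon to give diol A5.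
- For: the C8 carbinol and the vinylic bromide arrive in one step, and A5 is only a lactone reduction, an oxetane closure and a bromination from the target. On step count after ring closure it is the strongest option.
- Against: the closure needs a vinyl cation bent into a six-membered ring. A strong Lewis acid is brought together with an isopropenyl group, an allylic lactone C–O bond and a tertiary α-hydroxy aldehyde that can undergo ketol shift. Nothing controls the required cis relation between the C8 and C7 oxygens. A6 contains the same congested C11–C1–C7 triad, with a 1,1-dimethylpropargyl group that is harder to install than a carboxyl group.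
- Comparison: the chosen strategy closes the ring under neutral conditions and sets C8 in a separate, controllable reduction.

Key step: step 12

Assumption (chemistry): the (S,S)-cobalt salen catalyst of step 2 is taken to hydrolyse the (R)-epoxide and leave the (S)-epoxide, as with other monosubstituted oxiranes; the enantiomeric catalyst would be used if the sense were reversed.

## Route

Step 1
Reactants: 1 methacrolein (2-methylprop-2-enal)
Product: 2 rac-2-(prop-1-en-2-yl)oxirane
Conditions: trimethylsulfonium iodide, NaH, DMSO–THF, 0 °C to rt; distillation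
Reagents that add atoms: trimethylsulfonium iodide, C[S+](C)C.[I-]
Why: Corey–Chaykovsky epoxidation; the unstabilised sulfonium ylide adds to the carbonyl group of the enal and closes the oxirane, leaving the alkene untouched.

Step 2
Reactants: 2 rac-2-(prop-1-en-2-yl)oxirane
Product: 3 (S)-2-(prop-1-en-2-yl)oxirane
Conditions: (S,S)-(salen)Co(OAc) [(S,S)-N,N′-bis(3,5-di-tert-butylsalicylidene)cyclohexane-1,2-diamine cobalt acetate, trivalent cobalt] (0.5 mol %), H2O (0.55 equiv), neat, 0 °C to rt; distillation
Reagents that add atoms: none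
Why: Jacobsen hydrolytic kinetic resolution of a terminal epoxide; the catalyst hydrates the (R)-enantiomer selectively and the unreacted (S)-epoxide is distilled from the diol.

Step 3
Reactants: 4 tert-butyl 2-methylpropanoate; 5 methyl bromoacetate
Product: 6 1-tert-butyl 4-methyl 2,2-dimethylbutanedioate
Conditions: LiN(iPr)2, THF, −78 °C; then 5, −78 to 0 °C
Reagents that add atoms: none
Why: Alkylation of the lithium enolate of a hindered ester with an α-bromo ester; this builds the CMe2–CH2 unit with the hindered carboxyl already protected as its tert-butyl ester.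

Step 4
Reactants: 6 1-tert-butyl 4-methyl 2,2-dimethylbutanedioate
Product: 7 4-tert-butoxy-3,3-dimethyl-4-oxobutanoic acid
Conditions: LiOH·H2O, THF–MeOH–H2O, 0 °C to rt; 1 M HCl to pH 3 at 0 °C
Reagents that add atoms: lithium hydroxide, [Li+].[OH-]
Why: Selective saponification; the unhindered methyl ester is hydrolysed while the tert-butyl ester on a quaternary carbon is inert to hydroxide.

Step 5
Reactants: 7 4-tert-butoxy-3,3-dimethyl-4-oxobutanoic acid; 3 (S)-2-(prop-1-en-2-yl)oxirane
Product: 9 tert-butyl 2-methyl-2-[(5R)-2-oxo-5-(prop-1-en-2-yl)oxolan-3-yl]propanoate (both C3 epimers), via hydroxy acid 8 (not isolated)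
Conditions: LiN(iPr)2 (2.2 equiv), THF, −78 to 0 °C; 3, 0 °C to rt; 1 M HCl to pH 3 at 0 °C; then pyridinium p-toluenesulfonate (cat.), toluene, 50 °C
Reagents that add atoms: none
Why: Alkylation of a carboxylic acid dianion by a terminal epoxide: the enediolate attacks the unsubstituted oxirane carbon in an SN2 opening, so the C–O stereocentre is untouched (it is named R only because the priorities change), and the γ-hydroxy acid closes to the γ-lactone under mild acid; both α-epimers are used because that carbon becomes planar in step 6.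

Step 6
Reactants: 9 tert-butyl 2-methyl-2-[(5R)-2-oxo-5-(prop-1-en-2-yl)oxolan-3-yl]propanoate; 10 N,N′-dimethoxy-N,N′-dimethyloxamide
Product: 11 tert-butyl 2-[(3S,5R)-3-{2-[methoxy(methyl)amino]-2-oxoacetyl}-2-oxo-5-(prop-1-en-2-yl)oxolan-3-yl]-2-methylpropanoate
Conditions: LiN(iPr)2 (1.1 equiv), THF, −78 °C; 10 (1.5 equiv), −78 to −40 °C; AcOH, −78 °C
Reagents that add atoms: none
Why: Claisen-type C-acylation of a lithium lactone enolate by a Weinreb amide; the chelated tetrahedral adduct persists until the cold acidic quench, so neither a second addition nor retro-Claisen cleavage occurs, and the electrophile enters the enolate face anti to the isopropenyl group, setting the quaternary α-carbon (S) with the acyl group trans and the CMe2 ester branch cis to isopropenyl.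

Step 7
Reactants: 11 tert-butyl 2-[(3S,5R)-3-{2-[methoxy(methyl)amino]-2-oxoacetyl}-2-oxo-5-(prop-1-en-2-yl)oxolan-3-yl]-2-methylpropanoate
Product: 12 tert-butyl 2-[(3S,5R)-3-[(2S)-2-hydroxy-1-[methoxy(methyl)amino]-1-oxopropan-2-yl]-2-oxo-5-(prop-1-en-2-yl)oxolan-3-yl]-2-methylpropanoate
Conditions: MgBr2·OEt2 (1.5 equiv), CH2Cl2, −78 °C; MeMgBr (1.3 equiv), −78 °C; cold aq. NH4Cl
Reagents that add atoms: methylmagnesium bromide, C[Mg]Br
Why: Chelation-controlled Grignard addition to a ketone that is both an α-keto amide and a β-keto lactone; magnesium bridges the ketone and lactone carbonyl oxygens and holds them syn-coplanar, so methyl enters from the side of the ring CH2, away from the tert-alkyl ester branch, giving the (S) carbinol with its hydroxyl syn to the lactone carbonyl; the ketone is far more electrophilic than the amide, the lactone or the tert-butyl ester.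

Step 8
Reactants: 12 tert-butyl 2-[(3S,5R)-3-[(2S)-2-hydroxy-1-[methoxy(methyl)amino]-1-oxopropan-2-yl]-2-oxo-5-(prop-1-en-2-yl)oxolan-3-yl]-2-methylpropanoate
Product: 13 tert-butyl 2-[(3S,5R)-3-[(2S)-1-[methoxy(methyl)amino]-1-oxo-2-(triethylsilyloxy)propan-2-yl]-2-oxo-5-(prop-1-en-2-yl)oxolan-3-yl]-2-methylpropanoate
Conditions: Et3SiOTf, 2,6-lutidine, CH2Cl2, −78 to 0 °C
Reagents that add atoms: triethylsilyl trifluoromethanesulfonate, CC[Si](CC)(CC)OS(=O)(=O)C(F)(F)F
Why: Silylation of a hindered tertiary alcohol with a silyl triflate; the ether blocks lactonisation onto the neighbouring ester, retro-aldol cleavage and, later, oxa-Michael addition to the ynone.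

Step 9
Reactants: 13 tert-butyl 2-[(3S,5R)-3-[(2S)-1-[methoxy(methyl)amino]-1-oxo-2-(triethylsilyloxy)propan-2-yl]-2-oxo-5-(prop-1-en-2-yl)oxolan-3-yl]-2-methylpropanoate; 14 ethynyltrimethylsilane
Product: 15 tert-butyl 2-methyl-2-[(3S,5R)-2-oxo-3-[(2S)-3-oxo-2-(triethylsilyloxy)-5-(trimethylsilyl)pent-4-yn-2-yl]-5-(prop-1-en-2-yl)oxolan-3-yl]propanoate
Conditions: 14, n-BuLi, THF, −78 °C; then 13, −78 to −20 °C; aq. NH4Cl
Reagents that add atoms: none
Why: Weinreb ketone synthesis with a lithium acetylide; the chelated adduct stops at the ketone stage, the amide (activated by its α-oxygen) reacts ahead of the neopentyl-type lactone carbonyl and the inert tert-butyl ester, and no transition metal touches the allylic lactone C–O bond.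

Step 10
Reactants: 15 tert-butyl 2-methyl-2-[(3S,5R)-2-oxo-3-[(2S)-3-oxo-2-(triethylsilyloxy)-5-(trimethylsilyl)pent-4-yn-2-yl]-5-(prop-1-en-2-yl)oxolan-3-yl]propanoate
Product: 16 tert-butyl 2-[(3S,5R)-3-[(2S)-5-bromo-3-oxo-2-(triethylsilyloxy)pent-4-yn-2-yl]-2-oxo-5-(prop-1-en-2-yl)oxolan-3-yl]-2-methylpropanoate
Conditions: N-bromosuccinimide, AgNO3 (10 mol %), acetone, rt, dark
Reagents that add atoms: N-bromosuccinimide, O=C1CCC(=O)N1Br
Why: Silver-catalysed bromodesilylation of an alkynylsilane gives the 1-bromoalkyne directly; in acetone in the dark and without a nucleophile the 1,1-disubstituted alkene should not be attacked.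

Step 11
Reactants: 16 tert-butyl 2-[(3S,5R)-3-[(2S)-5-bromo-3-oxo-2-(triethylsilyloxy)pent-4-yn-2-yl]-2-oxo-5-(prop-1-en-2-yl)oxolan-3-yl]-2-methylpropanoate
Product: 18 2-[(3S,5R)-3-[(2S)-5-bromo-3-oxo-2-(triethylsilyloxy)pent-4-yn-2-yl]-2-oxo-5-(prop-1-en-2-yl)oxolan-3-yl]-2-methylpropanoic acid, via trimethylsilyl ester 17 (not isolated)
Conditions: Me3SiOTf, 2,6-lutidine, CH2Cl2, 0 °C; pH 4 aqueous buffer
Reagents that add atoms: none
Why: Silyl triflate-mediated cleavage of a tert-butyl ester (loss of 2-methylpropene) to the silyl ester, hydrolysed on work-up; the buffered non-nucleophilic conditions spare the triethylsilyl ether, the bromoalkynone and the lactone, and the acid cannot lactonise because the tertiary oxygen is silylated.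

Step 12
Reactants: 18 2-[(3S,5R)-3-[(2S)-5-bromo-3-oxo-2-(triethylsilyloxy)pent-4-yn-2-yl]-2-oxo-5-(prop-1-en-2-yl)oxolan-3-yl]-2-methylpropanoic acid
Product: 19 (3R,5S,6S)-9-bromo-6,10,10-trimethyl-3-(prop-1-en-2-yl)-6-(triethylsilyloxy)-2-oxaspiro[4.5]dec-8-ene-1,7-dione
Conditions: Ir[dF(CF3)ppy]2(dtbbpy)PF6 (2 mol %), Cs2CO3 (0.3 equiv), degassed DMF (0.01 M), 450 nm LEDs, rt
Reagents that add atoms: none
Why: Proposed new method: the photoexcited trivalent iridium complex oxidises the carboxylate of 18, which loses carbon dioxide to give the tertiary radical on the CMe2 carbon. This nucleophilic radical adds to the bromine-bearing alkyne carbon, β to the ketone, and closes ring A in the 6-endo-dig mode with the carbonyl inside the tether; the 5-exo mode would require attack at the α-carbon against the polarisation of the ynone. The resulting ring vinyl radical next to the ketone is reduced by the divalent iridium species and protonated (or takes a hydrogen atom from the medium), which returns the catalyst. The closest known reaction types are the photoredox decarboxylative hydroalkylation of activated alkynes and 6-endo radical cyclisations onto ynones; what is new is a bromoalkyne acceptor that keeps its halogen. Bromine is retained because the usual β-loss of a bromine atom from the adduct of a bromoalkyne would have to give a cyclohexyne in ring A. No stereocentre is formed; the spiro carbon and the silyloxy-bearing carbon are carried over from 18. The step needs endo over exo closure, addition to the ynone in preference to the isopropenyl group that sits cis to the radical on the lactone, and no conjugate addition of carboxylate to the bromoalkynone; polarity matching, the tether through the ketone, high dilution and a substoichiometric base are relied on for these.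

Step 13
Reactants: 19 (3R,5S,6S)-9-bromo-6,10,10-trimethyl-3-(prop-1-en-2-yl)-6-(triethylsilyloxy)-2-oxaspiro[4.5]dec-8-ene-1,7-dione
Product: 20 (3R,5S,6S,7R)-9-bromo-7-hydroxy-6,10,10-trimethyl-3-(prop-1-en-2-yl)-6-(triethylsilyloxy)-2-oxaspiro[4.5]dec-8-en-1-one
Conditions: NaBH4, CeCl3·7H2O, MeOH, −78 to −40 °C
Reagents that add atoms: none
Why: Luche 1,2-reduction; the cerium-modified borohydride attacks the carbonyl and not the β-bromoenone terminus, and with the α-silyloxy group pseudoaxial on the half-chair hydride enters from the opposite face, so the new hydroxyl (7R) is cis to the neighbouring silyloxy group.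

Step 14
Reactants: 20 (3R,5S,6S,7R)-9-bromo-7-hydroxy-6,10,10-trimethyl-3-(prop-1-en-2-yl)-6-(triethylsilyloxy)-2-oxaspiro[4.5]dec-8-en-1-one
Product: 21 (3R,5S,6S,7R)-9-bromo-6,10,10-trimethyl-3-(prop-1-en-2-yl)-6-(triethylsilyloxy)-7-(triisopropylsilyloxy)-2-oxaspiro[4.5]dec-8-en-1-one
Conditions: iPr3SiOTf, 2,6-lutidine, CH2Cl2, 0 °C to rt
Reagents that add atoms: triisopropylsilyl trifluoromethanesulfonate, CC(C)[Si](C(C)C)(C(C)C)OS(=O)(=O)C(F)(F)F
Why: Silylation of a hindered secondary allylic alcohol with a silyl triflate; the triisopropylsilyl group survives the acidic removal of the tertiary triethylsilyl ether and is later removed by fluoride without acid.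

Step 15
Reactants: 21 (3R,5S,6S,7R)-9-bromo-6,10,10-trimethyl-3-(prop-1-en-2-yl)-6-(triethylsilyloxy)-7-(triisopropylsilyloxy)-2-oxaspiro[4.5]dec-8-en-1-one
Product: 22 (3R,5S,6S,7R)-9-bromo-6-hydroxy-6,10,10-trimethyl-3-(prop-1-en-2-yl)-7-(triisopropylsilyloxy)-2-oxaspiro[4.5]dec-8-en-1-one
Conditions: HF·pyridine, pyridine, THF, 0 °C to rt
Reagents that add atoms: none
Why: Selective desilylation; under buffered HF a triethylsilyl ether is cleaved far faster than a triisopropylsilyl ether even when the former is tertiary, and lactone, vinyl bromide and alkene are inert.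

Step 16
Reactants: 22 (3R,5S,6S,7R)-9-bromo-6-hydroxy-6,10,10-trimethyl-3-(prop-1-en-2-yl)-7-(triisopropylsilyloxy)-2-oxaspiro[4.5]dec-8-en-1-one
Product: 23 (3R,5S,6S,7R)-9-bromo-6,10,10-trimethyl-3-(prop-1-en-2-yl)-7-(triisopropylsilyloxy)-2-oxaspiro[4.5]dec-8-ene-1,6-diol (lactol, both C1 epimers)
Conditions: iBu2AlH (3 equiv), CH2Cl2, −78 °C; aq. KNaC4H4O6 (potassium sodium tartrate)
Reagents that add atoms: none
Why: Partial reduction of a γ-lactone to the lactol at low temperature; the tertiary alkoxyaluminium hydride formed first sits cis to the lactone carbonyl and can deliver hydride internally, and the tetrahedral aluminate survives until work-up so no diol forms.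

Step 17
Reactants: 23 (3R,5S,6S,7R)-9-bromo-6,10,10-trimethyl-3-(prop-1-en-2-yl)-7-(triisopropylsilyloxy)-2-oxaspiro[4.5]dec-8-ene-1,6-diol
Product: 24 (1S,3R,5S,7S,8R)-10-bromo-7,11,11-trimethyl-3-(prop-1-en-2-yl)-8-(triisopropylsilyloxy)-4,6-dioxatricyclo[5.4.0.0(1,5)]undec-9-ene
Conditions: PPh3, diisopropyl azodicarboxylate, THF, 0 °C to rt
Reagents that add atoms: none
Why: Mitsunobu-type cyclodehydration of a hydroxy lactol, the reaction type used to close strained oxetane acetals; the more acidic, less hindered lactol hydroxyl is activated as the oxyphosphonium ion and displaced through the oxocarbenium ion by the cis tertiary hydroxyl in a 4-exo closure, the acetal centre (5S) can only form cis-fused, and the neutral medium does not reopen the acetal.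

Step 18
Reactants: 24 (1S,3R,5S,7S,8R)-10-bromo-7,11,11-trimethyl-3-(prop-1-en-2-yl)-8-(triisopropylsilyloxy)-4,6-dioxatricyclo[5.4.0.0(1,5)]undec-9-ene
Product: 25 (1S,3R,5S,7S,8R)-10-bromo-7,11,11-trimethyl-3-(prop-1-en-2-yl)-4,6-dioxatricyclo[5.4.0.0(1,5)]undec-9-en-8-ol
Conditions: Bu4NF, THF, 0 °C to rt
Reagents that add atoms: none
Why: Fluoride cleavage of the silyl ether under basic, non-acidic conditions, to which the acetal and the vinyl bromide are stable.

Step 19
Reactants: 25 (1S,3R,5S,7S,8R)-10-bromo-7,11,11-trimethyl-3-(prop-1-en-2-yl)-4,6-dioxatricyclo[5.4.0.0(1,5)]undec-9-en-8-ol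
Product: 26 (1S,3R,5S,7S,8S)-8,10-dibromo-7,11,11-trimethyl-3-(prop-1-en-2-yl)-4,6-dioxatricyclo[5.4.0.0(1,5)]undec-9-ene
Conditions: CBr4, PPh3, 2,6-lutidine, CH2Cl2, 0 °C to rt
Reagents that add atoms: carbon tetrabromide, BrC(Br)(Br)Br
Why: Appel reaction; bromide displaces the alkoxyphosphonium ion with inversion at C8 (8R alcohol to 8S bromide, bromine trans to the oxetane oxygen), the SN2′ path is closed because C10 is fully substituted, no β-hydrogen is available for elimination, and 2,6-lutidine buffers hydrogen bromide.

## Compound list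

1 | methacrolein (2-methylprop-2-enal) | C=C(C)C=O | starting material
2 | rac-2-(prop-1-en-2-yl)oxirane | C=C(C)C1CO1 | intermediate
3 | (S)-2-(prop-1-en-2-yl)oxirane | C=C(C)[C@H]1CO1 | intermediate
4 | tert-butyl 2-methylpropanoate | CC(C)C(=O)OC(C)(C)C | starting material
5 | methyl bromoacetate | COC(=O)CBr | starting material
6 | 1-tert-butyl 4-methyl 2,2-dimethylbutanedioate | COC(=O)CC(C)(C)C(=O)OC(C)(C)C | intermediate
7 | 4-tert-butoxy-3,3-dimethyl-4-oxobutanoic acid | OC(=O)CC(C)(C)C(=O)OC(C)(C)C | intermediate
8 | (4R)-2-(1-tert-butoxy-2-methyl-1-oxopropan-2-yl)-4-hydroxy-5-methylhex-5-enoic acid (both C2 epimers) | C=C(C)[C@H](O)CC(C(O)=O)C(C)(C)C(=O)OC(C)(C)C | intermediate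
9 | tert-butyl 2-methyl-2-[(5R)-2-oxo-5-(prop-1-en-2-yl)oxolan-3-yl]propanoate (both C3 epimers) | C=C(C)[C@H]1CC(C(=O)O1)C(C)(C)C(=O)OC(C)(C)C | intermediate
10 | N,N′-dimethoxy-N,N′-dimethyloxamide | CON(C)C(=O)C(=O)N(C)OC | starting material
11 | tert-butyl 2-[(3S,5R)-3-{2-[methoxy(methyl)amino]-2-oxoacetyl}-2-oxo-5-(prop-1-en-2-yl)oxolan-3-yl]-2-methylpropanoate | C=C(C)[C@H]1C[C@](C(=O)O1)(C(C)(C)C(=O)OC(C)(C)C)C(=O)C(=O)N(C)OC | intermediate
12 | tert-butyl 2-[(3S,5R)-3-[(2S)-2-hydroxy-1-[methoxy(methyl)amino]-1-oxopropan-2-yl]-2-oxo-5-(prop-1-en-2-yl)oxolan-3-yl]-2-methylpropanoate | C=C(C)[C@H]1C[C@](C(=O)O1)(C(C)(C)C(=O)OC(C)(C)C)[C@](C)(O)C(=O)N(C)OC | intermediate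
13 | tert-butyl 2-[(3S,5R)-3-[(2S)-1-[methoxy(methyl)amino]-1-oxo-2-(triethylsilyloxy)propan-2-yl]-2-oxo-5-(prop-1-en-2-yl)oxolan-3-yl]-2-methylpropanoate | C=C(C)[C@H]1C[C@](C(=O)O1)(C(C)(C)C(=O)OC(C)(C)C)[C@](C)(O[Si](CC)(CC)CC)C(=O)N(C)OC | intermediate
14 | ethynyltrimethylsilane | C#C[Si](C)(C)C | starting material
15 | tert-butyl 2-methyl-2-[(3S,5R)-2-oxo-3-[(2S)-3-oxo-2-(triethylsilyloxy)-5-(trimethylsilyl)pent-4-yn-2-yl]-5-(prop-1-en-2-yl)oxolan-3-yl]propanoate | C=C(C)[C@H]1C[C@](C(=O)O1)(C(C)(C)C(=O)OC(C)(C)C)[C@](C)(O[Si](CC)(CC)CC)C(=O)C#C[Si](C)(C)C | intermediate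
16 | tert-butyl 2-[(3S,5R)-3-[(2S)-5-bromo-3-oxo-2-(triethylsilyloxy)pent-4-yn-2-yl]-2-oxo-5-(prop-1-en-2-yl)oxolan-3-yl]-2-methylpropanoate | C=C(C)[C@H]1C[C@](C(=O)O1)(C(C)(C)C(=O)OC(C)(C)C)[C@](C)(O[Si](CC)(CC)CC)C(=O)C#CBr | intermediate
17 | trimethylsilyl 2-[(3S,5R)-3-[(2S)-5-bromo-3-oxo-2-(triethylsilyloxy)pent-4-yn-2-yl]-2-oxo-5-(prop-1-en-2-yl)oxolan-3-yl]-2-methylpropanoate | C=C(C)[C@H]1C[C@](C(=O)O1)(C(C)(C)C(=O)O[Si](C)(C)C)[C@](C)(O[Si](CC)(CC)CC)C(=O)C#CBr | intermediate
18 | 2-[(3S,5R)-3-[(2S)-5-bromo-3-oxo-2-(triethylsilyloxy)pent-4-yn-2-yl]-2-oxo-5-(prop-1-en-2-yl)oxolan-3-yl]-2-methylpropanoic acid | C=C(C)[C@H]1C[C@](C(=O)O1)(C(C)(C)C(=O)O)[C@](C)(O[Si](CC)(CC)CC)C(=O)C#CBr | intermediate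
19 | (3R,5S,6S)-9-bromo-6,10,10-trimethyl-3-(prop-1-en-2-yl)-6-(triethylsilyloxy)-2-oxaspiro[4.5]dec-8-ene-1,7-dione | C=C(C)[C@H]1C[C@@]2(C(=O)O1)[C@](C)(O[Si](CC)(CC)CC)C(=O)C=C(Br)C2(C)C | intermediate
20 | (3R,5S,6S,7R)-9-bromo-7-hydroxy-6,10,10-trimethyl-3-(prop-1-en-2-yl)-6-(triethylsilyloxy)-2-oxaspiro[4.5]dec-8-en-1-one | C=C(C)[C@H]1C[C@@]2(C(=O)O1)[C@](C)(O[Si](CC)(CC)CC)[C@H](O)C=C(Br)C2(C)C | intermediate
21 | (3R,5S,6S,7R)-9-bromo-6,10,10-trimethyl-3-(prop-1-en-2-yl)-6-(triethylsilyloxy)-7-(triisopropylsilyloxy)-2-oxaspiro[4.5]dec-8-en-1-one | C=C(C)[C@H]1C[C@@]2(C(=O)O1)[C@](C)(O[Si](CC)(CC)CC)[C@H](O[Si](C(C)C)(C(C)C)C(C)C)C=C(Br)C2(C)C | intermediate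
22 | (3R,5S,6S,7R)-9-bromo-6-hydroxy-6,10,10-trimethyl-3-(prop-1-en-2-yl)-7-(triisopropylsilyloxy)-2-oxaspiro[4.5]dec-8-en-1-one | C=C(C)[C@H]1C[C@@]2(C(=O)O1)[C@](C)(O)[C@H](O[Si](C(C)C)(C(C)C)C(C)C)C=C(Br)C2(C)C | intermediate
23 | (3R,5S,6S,7R)-9-bromo-6,10,10-trimethyl-3-(prop-1-en-2-yl)-7-(triisopropylsilyloxy)-2-oxaspiro[4.5]dec-8-ene-1,6-diol (both C1 epimers) | C=C(C)[C@H]1C[C@@]2(C(O)O1)[C@](C)(O)[C@H](O[Si](C(C)C)(C(C)C)C(C)C)C=C(Br)C2(C)C | intermediate
24 | (1S,3R,5S,7S,8R)-10-bromo-7,11,11-trimethyl-3-(prop-1-en-2-yl)-8-(triisopropylsilyloxy)-4,6-dioxatricyclo[5.4.0.0(1,5)]undec-9-ene | C=C(C)[C@H]1C[C@@]23[C@@H](O1)O[C@]2(C)[C@H](O[Si](C(C)C)(C(C)C)C(C)C)C=C(Br)C3(C)C | intermediate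
25 | (1S,3R,5S,7S,8R)-10-bromo-7,11,11-trimethyl-3-(prop-1-en-2-yl)-4,6-dioxatricyclo[5.4.0.0(1,5)]undec-9-en-8-ol | C=C(C)[C@H]1C[C@@]23[C@@H](O1)O[C@]2(C)[C@H](O)C=C(Br)C3(C)C | intermediate
26 | (1S,3R,5S,7S,8S)-8,10-dibromo-7,11,11-trimethyl-3-(prop-1-en-2-yl)-4,6-dioxatricyclo[5.4.0.0(1,5)]undec-9-ene | C=C(C)[C@H]1C[C@@]23[C@@H](O1)O[C@]2(C)[C@@H](Br)C=C(Br)C3(C)C | target

## Step count and least certain steps

Total: 19 steps. Longest linear sequence: 17 steps (steps 3 to 19, from 4); steps 1 and 2 are a two-step branch that supplies 3 to step 5.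

**Step 12 (key step).**
- What may go wrong: consumption of the bromoalkynone by conjugate addition of the carboxylate before the radical is formed; quenching of the ring vinyl radical by hydrogen abstraction from the solvent, so that the reduced photocatalyst is not reoxidised and turnover stops; reductive loss of bromine; competing addition of the tertiary radical to the isopropenyl group.
- Fallback (known reactions only): it sets out from 15. Na2B4O7·10H2O in aqueous methanol removes the alkynyl silyl group to give tert-butyl 2-methyl-2-[(3S,5R)-2-oxo-3-[(2S)-3-oxo-2-(triethylsilyloxy)pent-4-yn-2-yl]-5-(prop-1-en-2-yl)oxolan-3-yl]propanoate F1. The conditions of step 11 then give the terminal ynone acid F2. The iridium photocatalyst and base of step 12 effect the decarboxylative 6-endo hydroalkylation of this terminal ynone, a combination of two established reaction types, to give the debromo enone F3. Copper-catalysed conjugate borylation (CuCl, NaOtBu, bis(2-diphenylphosphinophenyl) ether, bis(pinacolato)diboron, MeOH, THF) gives the β-boryl ketone F4, oxidised in the same flask with NaBO3·4H2O to the β-hydroxy ketone F5. Dess–Martin oxidation gives the 1,3-diketone F6. Ph3PBr2 with Et3N converts F6 into the β-bromoenone, bromide being expected to enter at the carbonyl next to CMe2, the less shielded of the two, and the route is rejoined at 19. This costs six steps in place of three.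

**Step 6.**
- What may go wrong: failure of carbon–carbon bond formation at the crowded enolate carbon (proton return or O-acylation), or erosion of the facial selectivity that sets the spiro centre.
- Fallback: it sets out from 9 and 10. One amide group of 10 is reduced with iBu2AlH (1 equiv, −78 °C) to N-methoxy-N-methyl-2-oxoacetamide F7. Aldol addition of the lithium enolate of 9 to this aldehyde, the least demanding electrophile for a hindered enolate, gives the β-hydroxy amide F8 with the same sense of attack anti to isopropenyl. Dess–Martin oxidation returns to 11.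

**Step 7.**
- What may go wrong: addition through a non-chelated rotamer, giving the epimer at the new carbinol carbon; attack at the amide carbonyl; fragmentation of the magnesium alkoxide by retro-Claisen cleavage on warming.
- Fallback: it sets out from 9 and bypasses 11. One equivalent of MeMgBr added to 10 gives N-methoxy-N-methyl-2-oxopropanamide F9. Aldol addition of the lithium enolate of 9 to this ketone in THF with a strongly coordinating cosolvent forms the C1–C7 bond and the carbinol centre in one closed transition state. With chelation of the keto amide suppressed, the larger amide group should take the equatorial position, which maps onto 12, where the route is rejoined. The sense of induction would have to be confirmed.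

**Step 17.**
- What may go wrong: ionisation of the activated lactol without ring closure, capture of the oxocarbenium ion by the hydrazide anion, or reopening of the strained acetal during isolation.
- Fallback: it sets out from 23. Cl3CCN with catalytic 1,8-diazabicyclo[5.4.0]undec-7-ene converts the lactol hydroxyl selectively into the trichloroacetimidate F10. Catalytic BF3·OEt2 at −78 °C over molecular sieves then releases the oxocarbenium ion with no external nucleophile present, so the cis tertiary hydroxyl closes the oxetane, with a cold Et3N quench. The route is rejoined at 24.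

**Step 19.**
- What may go wrong: slow displacement at a carbon next to the fully substituted C7, so that the phosphonium intermediate ionises to the allyl cation with loss of configuration at C8, or hydrogen bromide opens the acetal.
- Fallback: it sets out from 25. Methanesulfonyl chloride and Et3N at −20 °C give the methanesulfonate F11, and LiBr in acetone then displaces it with inversion. Activation and substitution are separated, and the bromide source is halide alone. The product is 26.

## Further compounds

F1 | step 12 | tert-butyl 2-methyl-2-[(3S,5R)-2-oxo-3-[(2S)-3-oxo-2-(triethylsilyloxy)pent-4-yn-2-yl]-5-(prop-1-en-2-yl)oxolan-3-yl]propanoate | C=C(C)[C@H]1C[C@](C(=O)O1)(C(C)(C)C(=O)OC(C)(C)C)[C@](C)(O[Si](CC)(CC)CC)C(=O)C#C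
F2 | step 12 | 2-methyl-2-[(3S,5R)-2-oxo-3-[(2S)-3-oxo-2-(triethylsilyloxy)pent-4-yn-2-yl]-5-(prop-1-en-2-yl)oxolan-3-yl]propanoic acid | C=C(C)[C@H]1C[C@](C(=O)O1)(C(C)(C)C(O)=O)[C@](C)(O[Si](CC)(CC)CC)C(=O)C#C
F3 | step 12 | (3R,5S,6S)-6,10,10-trimethyl-3-(prop-1-en-2-yl)-6-(triethylsilyloxy)-2-oxaspiro[4.5]dec-8-ene-1,7-dione | C=C(C)[C@H]1C[C@@]2(C(=O)O1)[C@](C)(O[Si](CC)(CC)CC)C(=O)C=CC2(C)C
F4 | step 12 | (3R,5S,6S)-6,10,10-trimethyl-3-(prop-1-en-2-yl)-9-(4,4,5,5-tetramethyl-1,3,2-dioxaborolan-2-yl)-6-(triethylsilyloxy)-2-oxaspiro[4.5]decane-1,7-dione (both C9 epimers) | C=C(C)[C@H]1C[C@@]2(C(=O)O1)[C@](C)(O[Si](CC)(CC)CC)C(=O)CC(B3OC(C)(C)C(C)(C)O3)C2(C)C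
F5 | step 12 | (3R,5S,6S)-9-hydroxy-6,10,10-trimethyl-3-(prop-1-en-2-yl)-6-(triethylsilyloxy)-2-oxaspiro[4.5]decane-1,7-dione (both C9 epimers) | C=C(C)[C@H]1C[C@@]2(C(=O)O1)[C@](C)(O[Si](CC)(CC)CC)C(=O)CC(O)C2(C)C
F6 | step 12 | (3R,5S,6S)-6,10,10-trimethyl-3-(prop-1-en-2-yl)-6-(triethylsilyloxy)-2-oxaspiro[4.5]decane-1,7,9-trione | C=C(C)[C@H]1C[C@@]2(C(=O)O1)[C@](C)(O[Si](CC)(CC)CC)C(=O)CC(=O)C2(C)C
F7 | step 6 | N-methoxy-N-methyl-2-oxoacetamide | O=CC(=O)N(C)OC
F8 | step 6 | tert-butyl 2-[(3S,5R)-3-{1-hydroxy-2-[methoxy(methyl)amino]-2-oxoethyl}-2-oxo-5-(prop-1-en-2-yl)oxolan-3-yl]-2-methylpropanoate (both carbinol epimers) | C=C(C)[C@H]1C[C@](C(=O)O1)(C(C)(C)C(=O)OC(C)(C)C)C(O)C(=O)N(C)OC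
F9 | step 7 | N-methoxy-N-methyl-2-oxopropanamide | CC(=O)C(=O)N(C)OC
F10 | step 17 | (3R,5S,6S,7R)-9-bromo-6-hydroxy-6,10,10-trimethyl-3-(prop-1-en-2-yl)-7-(triisopropylsilyloxy)-2-oxaspiro[4.5]dec-8-en-1-yl 2,2,2-trichloroacetimidate | C=C(C)[C@H]1C[C@@]2(C(OC(=N)C(Cl)(Cl)Cl)O1)[C@](C)(O)[C@H](O[Si](C(C)C)(C(C)C)C(C)C)C=C(Br)C2(C)C
F11 | step 19 | (1S,3R,5S,7S,8R)-10-bromo-7,11,11-trimethyl-3-(prop-1-en-2-yl)-4,6-dioxatricyclo[5.4.0.0(1,5)]undec-9-en-8-yl methanesulfonate | C=C(C)[C@H]1C[C@@]23[C@@H](O1)O[C@]2(C)[C@H](OS(C)(=O)=O)C=C(Br)C3(C)C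
A1 | alternative 1 | 3-bromo-2,2,6-trimethyl-1-[(2R)-3-methyl-2-(triethylsilyloxy)but-3-en-1-yl]-6-(triethylsilyloxy)-5-(triisopropylsilyloxy)cyclohex-3-ene-1-carboxylic acid | C=C(C)[C@H](O[Si](CC)(CC)CC)C[C@@]1(C(O)=O)[C@](C)(O[Si](CC)(CC)CC)[C@H](O[Si](C(C)C)(C(C)C)C(C)C)C=C(Br)C1(C)C
A2 | alternative 1 | 6-(1-bromo-2-methylprop-1-en-1-yl)-4-methyl-3-[(2R)-3-methyl-2-(triethylsilyloxy)but-3-en-1-yl]-4-(triethylsilyloxy)-5-(triisopropylsilyloxy)oxan-2-one | C=C(C)[C@H](O[Si](CC)(CC)CC)CC1C(=O)OC(C(Br)=C(C)C)[C@@H](O[Si](C(C)C)(C(C)C)C(C)C)[C@@]1(C)O[Si](CC)(CC)CC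
A3 | alternative 2 | 7-(tert-butyldimethylsilyloxy)-6-hydroxy-6,10,10-trimethyl-3-(prop-1-en-2-yl)-2-oxaspiro[4.5]decane-1,9-dione | C=C(C)[C@H]1C[C@@]2(C(=O)O1)[C@](C)(O)[C@H](O[Si](C)(C)C(C)(C)C)CC(=O)C2(C)C
A4 | alternative 2 | (5R)-3-[5-(tert-butyldimethylsilyloxy)-2-methyl-3,6-dioxoheptan-2-yl]-5-(prop-1-en-2-yl)furan-2(5H)-one | C=C(C)[C@H]1C=C(C(=O)O1)C(C)(C)C(=O)C[C@@H](O[Si](C)(C)C(C)(C)C)C(C)=O
A5 | alternative 3 | 9-bromo-6,7-dihydroxy-6,10,10-trimethyl-3-(prop-1-en-2-yl)-2-oxaspiro[4.5]dec-8-en-1-one | C=C(C)[C@H]1C[C@@]2(C(=O)O1)[C@](C)(O)[C@H](O)C=C(Br)C2(C)C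
A6 | alternative 3 | 2-hydroxy-2-[3-(2-methylbut-3-yn-2-yl)-2-oxo-5-(prop-1-en-2-yl)oxolan-3-yl]propanal | C=C(C)[C@H]1C[C@](C(=O)O1)(C(C)(C)C#C)[C@](C)(O)C=O
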